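Decide first which concentration sets the pace of the loss of single product; I choose [reagent], and you count the clock while reagent is present.

the same everywhere: starting material 20 mM

| charge | reagent | remark | time |
|---|---|---|---|
| Friday's | 1.1 equiv | run made earlier |  |
| Wednesday's | 3.3 equiv | run made earlier |  |
| amber | 0.800 equiv |  | 5.0 min |
| blue | 1.20 equiv |  | 5.0 min |
| teal | 1.50 equiv |  | 5.0 min |
| ochre | 2.50 equiv |  | 5.0 min |

- Friday's (time / min: single product / %): 0.167: 45; 0.417: 48; 0.667: 47; 1.00: 49; 1.50: 46; 2.00: 44; 2.50: 39
- Wednesday's (time / min: single product / %): 0.333: 21; 0.667: 11; 1.00: 5; 1.33: 3; 2.00: 2; 2.50: 0

(standard deviation of a reading: 1.5 percentage points)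

- amount of single product at the end, in percent of the starting material charged for amber, blue, teal, ochre, in this order
- how that number moves from the first to the last of them (falls, then rises / rises all the way / rises, then falls / hardly changes / falls all the way)

- the numbers in the tables scatter with a standard deviation of 1.5 percentage points
- "hardly changes" means that all values lie within two and a half points (for a concentration: within two and a half percent of the largest)

In Wednesday's run, 3.3 equiv of reagent is charged, far more than Friday's, and single product falls from 21 % at 0.333 min to 5 % at 1.00 min. Reagent is being used up over this stretch, so the decay has no constant half-life; those two readings give only an average, 0.322 min as the mean time in which single product halves in Wednesday's run, its working life.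

Now take Friday's run, the neighbour of blue, with 1.1 equiv against 1.20 equiv. From 1.00 min to 2.50 min it spans 4.66 working lives, so at Wednesday's average pace single product would drop by a factor of 25.2. The readings go from 49 % to 39 %, a factor of 1.26, which is much smaller. So you may conclude that Friday's single product is no longer being lost at Wednesday's average pace by then.

My own reckoning follows from this: a flask ends near what stood when its reagent stopped acting, less a slow tail. Blue should therefore end not far below Friday's last reading. Amber, charged with less than Friday, should end lower, and so should ochre, charged with more, which spends longer under reagent. I expect a row that rises, then falls.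

The forecast differs from mine. It gives 38 %, 31 %, 13 % and 0.2 %, a row that falls all the way, on the ground that single product “decays slowly through leftover reagent”.

The flasks give 29.1 %, 38.5 %, 39.0 % and 15.7 %: the row rises, then falls.

    starting material + reagent → single product + by-product (k = 6.10 M⁻¹ s⁻¹)
    reagent + single product → double product + by-product (k = 2.80 M⁻¹ s⁻¹)
    reagent + double product → triple product + by-product (k = 6.40 M⁻¹ s⁻¹)
    starting material + single product → side product (k = 0.320 M⁻¹ s⁻¹)
    crystals ⇌ by-product, rate k5*(cs5 - [by-product]) while solid is left; crystals form when [by-product] > cs5 (solubility = 6.60 mM, k = 0.970 s⁻¹)

In amber, at the concentrations as charged, single product has a half-life of 0.26 min by the step with reagent, shorter than the 1.8 min by the step with starting material. Yet blue's reagent reads 0 % at 2.50 min, and blue's 5.0 min is 15.5 working lives of 0.322 min, while its single product ends at 38.5 %. Ochre's reagent reads 0.580 % of its charge at 2.50 min, and over the next 7.76 working lives its single product goes from 16.3 % to 15.7 %.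

The numbers in the tables come from a simulation for an exercise.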